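**Assumptions and conventions.** (R)-5-Methylcyclohex-2-en-1-one (6) is taken as a purchasable, pulegone-derived catalogue enone. Locants C1–C20 are those of the target (C11 bears OAc, C12 the methyl, C2–O–C9 is the oxolane, C3–O–C16 the oxepane). α is the ring-A face carrying C2 and C9; β is the face carrying H-1 and H-10.

## Retrosynthetic overview

1. The target comes from iodo-aldehyde 31 by a Nozaki–Hiyama–Kishi closure of the nine-membered ring (C6–C7), the last C–C bond made.
2. The oxolane (C2–O–C9) and the oxepane (C3–O–C16) are made in one flask from monocyclic (2Z)-alkene 26: 2,3-epoxidation, opening at C2 by the C9 hydroxyl, then capture of C16 by the freed C3 alkoxide. This is the order in which the two ether bridges are thought to arise in the coral.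
3. The C11-OH/C12-Me pattern comes from an 11α,12α-epoxide (1,2-hydride shift, then reduction); the C9–C10 bond comes from a suprafacial [2,3]-Wittig shift out of a C12 tertiary ether.
4. Ring A comes from enone 6, isopropenylmagnesium bromide and (Z)-alkenyl iodide 5 in a three-component coupling; the remaining carbons come from 1-bromo-2-butyne, propyne and a bromo acetal.
5. Ring order: cyclohexane (bought) → oxolane → oxepane (same flask) → oxonene.

## Route

Step 1
Reactants: 1 2-(2-bromoethyl)-1,3-dioxolane; 2 propyne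
Product: 5 2-[(3Z)-4-iodo-3-methylbut-3-en-1-yl]-1,3-dioxolane, via Grignard reagent 3 (not isolated), via (Z)-alkenylcopper 4 (not isolated)
Conditions: Mg, THF, 30 °C; CuBr·SMe2, Et2O–Me2S, −45 °C; propyne, −25 °C; I2, −78 → 0 °C
Reagents that add atoms: iodine (SMILES: II)
Why: Normant carbocupration adds R and Cu syn across propyne with Cu on the terminal carbon, and iodinolysis with retention gives the iodide with I cis to the chain, which fixes the later (2Z) geometry.

Step 2
Reactants: 6 (R)-5-methylcyclohex-2-en-1-one; 7 isopropenylmagnesium bromide; 5 2-[(3Z)-4-iodo-3-methylbut-3-en-1-yl]-1,3-dioxolane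
Product: 10 (2S,3R,5R)-2-[(1Z)-4-(1,3-dioxolan-2-yl)-2-methylbut-1-enyl]-5-methyl-3-isopropenylcyclohexanone, via bromomagnesium enolate 8 (not isolated), via chlorozinc enolate 9 (not isolated)
Conditions: 7, CuBr·SMe2 (5 mol %), THF, −78 °C; ZnCl2, −78 → 0 °C; 5, Pd2(dba)3 (2 mol %), Q-Phos (4 mol %), rt
Reagents that add atoms: none
Why: Proposed new method: copper-catalysed 1,4-addition enters axially trans to the C12 methyl (setting C14) and gives the C10/C1 enolate regiospecifically; after Mg→Zn exchange, Pd(0) inserts into the vinyl iodide, the zinc enolate transmetalates, and reductive elimination places the alkenyl group at C1 trans to the new isopropenyl group with retention of the Z geometry; the closest known reactions are conjugate addition–enolate trapping and Negishi-type Pd-catalysed α-alkenylation of ketone zinc enolates.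

Step 3
Reactants: 10 the ketone from step 2
Product: 12 (5R,6S)-6-[(1Z)-4-(1,3-dioxolan-2-yl)-2-methylbut-1-enyl]-3-methyl-5-isopropenylcyclohex-2-enone, via silyl enol ether 11 (not isolated)
Conditions: LDA, TMSCl (internal quench), THF, −78 °C; Pd(OAc)2 (1.05 equiv), MeCN, rt
Reagents that add atoms: none
Why: Kinetic deprotonation takes the unhindered C11 methylene rather than the C1 methine, and Saegusa–Ito oxidation gives the β-methyl enone; the C12 centre, having relayed chirality to C14, is deliberately erased and rebuilt in step 10.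

Step 4
Reactants: 12 the enone from step 3
Product: 13 11α,12α-epoxy ketone (oxirane O trans to the isopropenyl group)
Conditions: 30 % H2O2, NaOH (0.3 equiv), MeOH, 0 °C
Reagents that add atoms: hydrogen peroxide (SMILES: OO)
Why: In this Weitz–Scheffer epoxidation the hydroperoxide anion adds axially to C12 anti to the C14 isopropenyl group (as with carvone), so the oxirane lies on the α face.

Step 5
Reactants: 13 the epoxy ketone from step 4
Product: 14 tertiary allylic alcohol (C12-OH α and C12-Me β; C10=C11)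
Conditions: N2H4·H2O, AcOH (cat.), MeOH, 0 °C → rt
Reagents that add atoms: none
Why: The Wharton transposition (epoxy hydrazone → vinyl diazene → loss of N2) moves the alkene to C10=C11 and leaves the C12–O bond untouched on the α face.

Step 6
Reactants: 14 the allylic alcohol from step 5; 15 1-bromo-2-butyne
Product: 16 but-2-ynyl ether of 14
Conditions: KH, 15, 18-crown-6 (cat.), THF, 0 °C → rt
Reagents that add atoms: none
Why: This is a Williamson etherification of a tertiary alkoxide with an SN2-reactive propargylic bromide, and no stereocentre is touched.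

Step 7
Reactants: 16 the propargyl ether from step 6
Product: 17 (9S)-propargylic alcohol (C10 carries α-CH(OH)C≡CCH3; C11=C12-Me)
Conditions: n-BuLi, THF, −78 → −40 °C; aq. NH4Cl
Reagents that add atoms: none
Why: The [2,3]-Wittig rearrangement is suprafacial, so C9 is delivered from the α-oriented C12–O to the α face of C10 (cis to the C1 chain) while the alkene moves to C11=C12; the exo-alkynyl envelope transition state is expected to give the (9S) carbinol, which is the wrong C9 epimer and is corrected in step 9.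

Step 8
Reactants: 17 the alcohol from step 7
Product: 18 11α,12α-epoxide of 17
Conditions: VO(acac)2 (5 mol %), t-BuOOH (1.1 equiv), CH2Cl2, 0 °C
Reagents that add atoms: tert-butyl hydroperoxide (SMILES: CC(C)(C)OO)
Why: In this vanadium-catalysed directed epoxidation the homoallylic C9 hydroxyl sits on the α face and delivers oxygen syn to C11=C12 through a six-membered vanadate transition state, which should outpace the seven-membered delivery to the bishomoallylic C2=C3.

Step 9
Reactants: 18 the epoxy alcohol from step 8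
Product: 19 (9R)-benzoate
Conditions: PhCO2H, PPh3, DIAD, toluene, 0 °C → rt
Reagents that add atoms: benzoic acid (SMILES: OC(=O)c1ccccc1)
Why: Mitsunobu SN2 displacement at the propargylic carbinol inverts C9 to the configuration of the target, and the ester masks the hydroxyl during the Lewis-acid step.

Step 10
Reactants: 19 the benzoate from step 9
Product: 21 (11R,12R)-11α-alcohol with 12α-methyl, via C11 ketone 20 (not isolated)
Conditions: BF3·OEt2, CH2Cl2, −78 °C; then NaBH4, MeOH, −78 → −30 °C
Reagents that add atoms: none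
Why: In the Meinwald rearrangement the epoxide ionises at tertiary C12 and the axial β-H on C11, antiperiplanar to the breaking C12–O bond, shifts to the β face of C12 (methyl now α, C11 a ketone); borohydride then attacks the ketone from the β face because the α face is blocked by the axial C10 and C12 substituents, giving the 11α-alcohol.

Step 11
Reactants: 21 the alcohol from step 10
Product: 23 (9R)-iodo diol with a (Z)-CH=C(I)CH3 unit, via vinylalanate 22 (not isolated)
Conditions: Red-Al (5 equiv), THF, 0 °C → rt; then I2, −78 → 0 °C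
Reagents that add atoms: iodine (SMILES: II)
Why: Red-Al cleaves the benzoate, and the resulting C9 alkoxyaluminate delivers hydride to C8 in a trans-hydroalumination that places Al on C7 in a five-membered alanate; iodinolysis with retention gives the (Z)-γ-iodo allylic alcohol.

Step 12
Reactants: 23 the iodo diol from step 11
Product: 25 (15R)-triol (C9-OH; C11-OH; C16-OH), via alkylborane 24 (not isolated)
Conditions: 9-BBN (4 equiv), THF, 0 °C → rt; then NaOH, H2O2, 0 °C
Reagents that add atoms: hydrogen peroxide (SMILES: OO)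
Why: 9-BBN hydroborates only the 1,1-disubstituted alkene (anti-Markovnikov), and with the C14–H eclipsing the C=CH2 bond the borane approaches anti to the more substituted ring carbon C1, which is expected to give (15R).

Step 13
Reactants: 25 the triol from step 12
Product: 26 C16 mono-tosylate
Conditions: TsCl (1.1 equiv), Et3N, DMAP (cat.), CH2Cl2, −10 °C
Reagents that add atoms: p-toluenesulfonyl chloride (SMILES: Cc1ccc(cc1)S(=O)(=O)Cl)
Why: Sulfonylation takes the primary hydroxyl over the two hindered secondary ones and installs the leaving group for the oxepane.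

Step 14
Reactants: 26 the tosylate from step 13
Product: 29 tricyclic oxolane–oxepane alcohol (11α-OH), via epoxide 27 (not isolated), via hydroxy-oxolane 28 (not isolated)
Conditions: D-fructose-derived Shi ketone (30 mol %), Oxone, K2CO3, Bu4NHSO4, MeCN–DMM–borate buffer (pH 10.5), 0 °C; then NaH (3 equiv), THF, 0 °C → rt
Reagents that add atoms: potassium peroxymonosulfate (SMILES: [K+].[O-]S(=O)(=O)OO)
Why: Shi epoxidation (reagent control, trisubstituted alkene only; the iodoalkene is inert) gives the (2R,3S)-epoxide; under base the C9 alkoxide opens it at the less substituted C2 by 5-exo SN2 with inversion, giving the 2,9-cis oxolane and fixing C2 and C3, and the freed C3 alkoxide displaces the primary tosylate (7-exo-tet) to close the oxepane.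

Step 15
Reactants: 29 the tricyclic alcohol from step 14
Product: 30 11-acetate
Conditions: Ac2O, pyridine, DMAP (cat.), CH2Cl2, rt
Reagents that add atoms: acetic anhydride (SMILES: CC(=O)OC(C)=O)
Why: Acylation of the only free hydroxyl, with no stereochemical change.

Step 16
Reactants: 30 the acetate from step 15
Product: 31 C6 aldehyde
Conditions: PPTS (cat.), acetone–H2O (4:1), 55 °C
Reagents that add atoms: water (SMILES: O)
Why: Mild acetal hydrolysis frees the aldehyde and leaves the acetate, the ethers and the vinyl iodide intact.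

Step 17
Reactants: 31 the iodo-aldehyde from step 16
Product: 32 target CNP0289966.2
Conditions: CrCl2 (10 equiv), NiCl2 (2 mol %), DMSO, rt, 2 mM
Reagents that add atoms: none
Why: In the Nozaki–Hiyama–Kishi reaction the alkenyl iodide (Ni insertion, transmetalation to Cr) adds to the aldehyde with retention of the Z geometry and closes the nine-membered ring at C6–C7; the (6R) carbinol is expected from attack on the outward-facing aldehyde face of the folded 2,9-cis-bridged precursor, as in related NHK closures of this ring.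

## Compound list

1 | 2-(2-bromoethyl)-1,3-dioxolane | BrCCC1OCCO1 | starting material
2 | propyne | CC#C | starting material
3 | [2-(1,3-dioxolan-2-yl)ethyl]magnesium bromide | Br[Mg]CCC1OCCO1 | intermediate
4 | (Z)-[4-(1,3-dioxolan-2-yl)-2-methylbut-1-enyl]copper (Cu cis to the chain) | [Cu]/C=C(C)\CCC1OCCO1 | intermediate
5 | 2-[(3Z)-4-iodo-3-methylbut-3-en-1-yl]-1,3-dioxolane (C2–C6 and C18) | I/C=C(C)\CCC1OCCO1 | intermediate
6 | (R)-5-methylcyclohex-2-en-1-one | C[C@@H]1CC=CC(=O)C1 | starting material
7 | isopropenylmagnesium bromide | CC(=C)[Mg]Br | starting material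
8 | bromomagnesium (3R,5R)-5-methyl-3-isopropenylcyclohex-1-en-1-olate | Br[Mg]OC1=C[C@H](C(C)=C)C[C@@H](C)C1 | intermediate
9 | chlorozinc (3R,5R)-5-methyl-3-isopropenylcyclohex-1-en-1-olate | Cl[Zn]OC1=C[C@H](C(C)=C)C[C@@H](C)C1 | intermediate
10 | (2S,3R,5R)-2-[(1Z)-4-(1,3-dioxolan-2-yl)-2-methylbut-1-enyl]-5-methyl-3-isopropenylcyclohexanone (C10 ketone; C1 chain α; C14 isopropenyl β; C12 methyl α) | O=C1C[C@H](C)C[C@@H](C(C)=C)[C@@H]1/C=C(C)\CCC1OCCO1 | intermediate
11 | C10=C11 trimethylsilyl enol ether of 10 | C[Si](C)(C)OC1=C[C@H](C)C[C@@H](C(C)=C)[C@@H]1/C=C(C)\CCC1OCCO1 | intermediate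
12 | (5R,6S)-6-[(1Z)-4-(1,3-dioxolan-2-yl)-2-methylbut-1-enyl]-3-methyl-5-isopropenylcyclohex-2-enone | O=C1C=C(C)C[C@@H](C(C)=C)[C@@H]1/C=C(C)\CCC1OCCO1 | intermediate
13 | 11α,12α-epoxide of 12 (oxirane O trans to isopropenyl, cis to the C1 chain) | O=C1[C@@H]2O[C@]2(C)C[C@@H](C(C)=C)[C@@H]1/C=C(C)\CCC1OCCO1 | intermediate
14 | 4-[(1Z)-4-(1,3-dioxolan-2-yl)-2-methylbut-1-enyl]-1-methyl-5-isopropenylcyclohex-2-en-1-ol, OH α (cis to the C1 chain, trans to isopropenyl) | C[C@]1(O)C=C[C@@H](/C=C(C)\CCC2OCCO2)[C@H](C(C)=C)C1 | intermediate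
15 | 1-bromo-2-butyne | CC#CCBr | starting material
16 | but-2-ynyl ether of 14 | C[C@]1(OCC#CC)C=C[C@@H](/C=C(C)\CCC2OCCO2)[C@H](C(C)=C)C1 | intermediate
17 | (9S)-1-(ring A)-but-2-yn-1-ol: C10 α-CH(OH)C≡CCH3, C1 α-alkenyl, C14 β-isopropenyl, C11=C12-Me | CC1=C[C@@H]([C@H](O)C#CC)[C@@H](/C=C(C)\CCC2OCCO2)[C@H](C(C)=C)C1 | intermediate
18 | 11α,12α-epoxide of 17 | C[C@]12O[C@H]1[C@@H]([C@H](O)C#CC)[C@@H](/C=C(C)\CCC3OCCO3)[C@H](C(C)=C)C2 | intermediate
19 | (9R)-benzoate (C9 inverted) of the 11α,12α-epoxide | C[C@]12O[C@H]1[C@@H]([C@@H](OC(=O)c3ccccc3)C#CC)[C@@H](/C=C(C)\CCC3OCCO3)[C@H](C(C)=C)C2 | intermediate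
20 | C11 ketone, C12 (R) with methyl α, (9R)-benzoate | C[C@H]1C(=O)[C@@H]([C@@H](OC(=O)c2ccccc2)C#CC)[C@@H](/C=C(C)\CCC2OCCO2)[C@H](C(C)=C)C1 | intermediate
21 | (11R,12R)-11α-alcohol, 12α-methyl, (9R)-benzoate | C[C@H]1[C@@H](O)[C@@H]([C@@H](OC(=O)c2ccccc2)C#CC)[C@@H](/C=C(C)\CCC2OCCO2)[C@H](C(C)=C)C1 | intermediate
22 | sodium bis(2-methoxyethoxy)aluminate, 1,2-oxaluminole spanning O9 and C7 (C11 hydroxyl drawn free) | [Na+].C[C@H]1[C@@H](O)[C@@H]([C@@H]2C=C(C)[Al-](OCCOC)(OCCOC)O2)[C@@H](/C=C(C)\CCC2OCCO2)[C@H](C(C)=C)C1 | intermediate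
23 | (9R)-diol with (Z)-CH=C(I)CH3 at C9; C9-OH and 11α-OH | C[C@H]1[C@@H](O)[C@@H]([C@@H](O)/C=C(\I)C)[C@@H](/C=C(C)\CCC2OCCO2)[C@H](C(C)=C)C1 | intermediate
24 | B-(C16-alkyl)-9-borabicyclo[3.3.1]nonane from 23 (hydroxyls drawn free) | C[C@H]1[C@@H](O)[C@@H]([C@@H](O)/C=C(\I)C)[C@@H](/C=C(C)\CCC2OCCO2)[C@H]([C@@H](C)CB2C3CCCC2CCC3)C1 | intermediate
25 | (15R)-triol: C9-OH, 11α-OH, C16-OH | C[C@H]1[C@@H](O)[C@@H]([C@@H](O)/C=C(\I)C)[C@@H](/C=C(C)\CCC2OCCO2)[C@H]([C@@H](C)CO)C1 | intermediate
26 | C16 p-toluenesulfonate of 25 | C[C@H]1[C@@H](O)[C@@H]([C@@H](O)/C=C(\I)C)[C@@H](/C=C(C)\CCC2OCCO2)[C@H]([C@@H](C)COS(=O)(=O)c2ccc(C)cc2)C1 | intermediate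
27 | (2R,3S)-2,3-epoxide of 26 | C[C@H]1[C@@H](O)[C@@H]([C@@H](O)/C=C(\I)C)[C@@H]([C@H]2O[C@@]2(C)CCC2OCCO2)[C@H]([C@@H](C)COS(=O)(=O)c2ccc(C)cc2)C1 | intermediate
28 | 2,9-cis-oxolane (2S,3S,9R) with C3 tertiary hydroxyl and C16 tosylate | C[C@H]1[C@@H](O)[C@H]2[C@H](/C=C(\I)C)O[C@H]([C@@](C)(O)CCC3OCCO3)[C@H]2[C@H]([C@@H](C)COS(=O)(=O)c2ccc(C)cc2)C1 | intermediate
29 | tricyclic oxolane–oxepane 11α-alcohol; C9 bears (Z)-CH=C(I)CH3 and C3 bears CH2CH2-(1,3-dioxolan-2-yl) | O[C@H]1[C@@H]2[C@@H]3[C@@H](C[C@H]1C)[C@@H](C)CO[C@@](C)(CCC4OCCO4)[C@H]3O[C@H]2/C=C(\I)C | intermediate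
30 | 11-acetate of 29 | CC(=O)O[C@H]1[C@@H]2[C@@H]3[C@@H](C[C@H]1C)[C@@H](C)CO[C@@](C)(CCC4OCCO4)[C@H]3O[C@H]2/C=C(\I)C | intermediate
31 | C6 aldehyde from 30 | CC(=O)O[C@H]1[C@@H]2[C@@H]3[C@@H](C[C@H]1C)[C@@H](C)CO[C@@](C)(CCC=O)[C@H]3O[C@H]2/C=C(\I)C | intermediate
32 | CNP0289966.2, (1S,2S,3S,6R,7Z,9S,10R,11R,12R,14S,15R) | CC(=O)O[C@H]1[C@@H]2[C@@H]3[C@@H](C[C@H]1C)[C@@H](C)CO[C@@]1(C)CC[C@@H](O)/C(C)=C\[C@@H]2O[C@@H]31 | target

## Step count and risks

Total steps: 17. Longest linear sequence: 17 (1 → 5 → 10 → … → 32; 16 counted from enone 6).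

**Step 2 (one-pot conjugate addition and zinc-enolate alkenylation).** If the tandem coupling fails, set out from 6 and 7 and trap the copper-catalysed adduct with TMSCl to isolate the regiodefined trimethylsilyl enol ether F1. Then couple F1 with iodide 5 through a tin enolate under Kuwajima–Migita conditions (Bu3SnF, PdCl2[P(o-tol)3]2, benzene, reflux). The alkenyl group again enters trans to the isopropenyl group and the sequence returns to the route at 10.

**Step 8 (directed epoxidation of C11=C12 in the presence of C2=C3).** If the vanadium catalyst does not discriminate between the two alkenes, both are epoxidised on purpose and the ether rings are closed in the other order. Set out from 17: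
- 9-BBN then H2O2 (the 1,1-disubstituted alkene reacts before the internal alkyne) gives the 16-hydroxy diol F2.
- VO(acac)2 with 2.5 equiv of t-BuOOH gives the bis-epoxide F3 (11α,12α and the C9-OH-directed 2S,3R oxirane).
- BF3·OEt2 then NaBH4: the C16 hydroxyl opens the 2,3-epoxide at tertiary C3 (7-endo, inversion) to give the oxepane and a C2 hydroxyl of target configuration, while the 11,12-epoxide undergoes the hydride shift and reduction of step 10. The product is the alkynyl triol F4.
- Red-Al then I2 gives the iodo triol F5.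
- PPh3 and DIAD close the oxolane by intramolecular Mitsunobu etherification: the C2 hydroxyl displaces the activated allylic (9S) carbinol with inversion. This returns to the route at 29 and makes step 9 unnecessary.

**Step 14 (epoxidation and double etherification in one flask).** If the tertiary alkoxide does not displace the tosylate cleanly, or the cascade gives mixtures, the two ring closures are separated and the oxepane is closed under neutral conditions. Set out from triol 25 (before tosylation). Shi epoxidation followed by K2CO3 in MeOH gives the hydroxy-oxolane triol F6 (C3-OH, 11α-OH, C16-OH). Tf2O (1 equiv) and 2,6-lutidine at −78 °C convert the primary hydroxyl into the primary triflate F7, which is captured at once by the neighbouring tertiary C3 hydroxyl. This returns to the route at 29.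

Further compounds
F1 | step 2 | (3R,5R)-5-methyl-3-isopropenyl-1-(trimethylsilyloxy)cyclohex-1-ene | C[Si](C)(C)OC1=C[C@H](C(C)=C)C[C@@H](C)C1
F2 | step 8 | (9S,15R)-diol from hydroboration of 17 (C9-OH and C16-OH; alkyne retained) | CC1=C[C@@H]([C@H](O)C#CC)[C@@H](/C=C(C)\CCC2OCCO2)[C@H]([C@@H](C)CO)C1
F3 | step 8 | bis-epoxide of F2: 11α,12α-epoxide and (2S,3R)-2,3-epoxide | C[C@]12O[C@H]1[C@@H]([C@H](O)C#CC)[C@@H]([C@@H]3O[C@]3(C)CCC3OCCO3)[C@H]([C@@H](C)CO)C2
F4 | step 8 | oxepane triol: (2S)-C2-OH, (9S)-C9-OH, 11α-OH, C9 bearing C≡CCH3 | C[C@@H]1C[C@H]2[C@@H](C)CO[C@@](C)(CCC3OCCO3)[C@@H](O)[C@@H]2[C@H]([C@H](O)C#CC)[C@@H]1O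
F5 | step 8 | oxepane triol with (Z)-CH=C(I)CH3 at the (9S) carbinol | C[C@@H]1C[C@H]2[C@@H](C)CO[C@@](C)(CCC3OCCO3)[C@@H](O)[C@@H]2[C@H]([C@H](O)/C=C(\I)C)[C@@H]1O
F6 | step 14 | 2,9-cis-oxolane triol: C3-OH, 11α-OH, C16-OH | C[C@H]1[C@@H](O)[C@H]2[C@H](/C=C(\I)C)O[C@H]([C@@](C)(O)CCC3OCCO3)[C@H]2[C@H]([C@@H](C)CO)C1
F7 | step 14 | C16 trifluoromethanesulfonate of F6 | C[C@H]1[C@@H](O)[C@H]2[C@H](/C=C(\I)C)O[C@H]([C@@](C)(O)CCC3OCCO3)[C@H]2[C@H]([C@@H](C)COS(=O)(=O)C(F)(F)F)C1
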